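**Retrosynthetic overview**

1. The side chain is numbered from the carboxyl carbon C1 to C9, which is bonded to C2 of the chromane. The acid comes from its ethyl ester and aryl silyl ether; the (Z)-C2=C3 olefin is made last by Still–Gennari olefination of a C3 aldehyde.
2. Key disconnection: C5–C6 together with C6–CH3, by a one-flask double Negishi coupling that joins three components around the C6=C7 olefin: a 1,1-dichloroalkene (C6 = CCl2, C7 = CH), the C3–C5 alkylzinc, then Me2Zn.
3. Enabling feature: C6 is the fully carbon-substituted end of the C6=C7 olefin. It carries C5 and a methyl group, while C7 carries only H and C8. C6 can therefore enter as a CCl2 carbon whose chlorine trans to C8 reacts first, so the order of the two couplings fixes the (E) geometry and both chlorines are removed in the same step.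
4. The dichloroalkene comes from a C7 aldehyde, obtained by cleaving the prenyl end of a chromane built from (R)-linalool. The vinyl group of linalool becomes C3–C4 (hydroboration, B-alkyl Suzuki coupling with a 1-iodo-2-bromoarene) and its tertiary O–H becomes O1–C8a.
5. Ring order: the benzene ring (ring A) is bought as 3-bromo-5-methylphenol; the dihydropyran ring (ring B) is closed in step 4 by palladium-catalysed O-arylation. The only stereocentre, C2, comes from linalool.

Key step: step 7

Remark on the chemistry: commercial (R)-(−)-linalool is assumed to be of high enantiomeric purity. No step breaks a bond to carbon at its carbinol centre, so its configuration is carried unchanged into C2 of the chromane; the R/S descriptor changes only where CIP priorities change (compounds 5, 8 and 9).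

**Step 1**
Reactants: 1 3-bromo-5-methylphenol
Product: 2 3-bromo-4-iodo-5-methylphenol
Conditions: NIS (1.05 equiv), TsOH·H2O (10 mol %), MeCN, 0 °C to rt
Reagents that add atoms: N-iodosuccinimide, O=C1CCC(=O)N1I
Why: Electrophilic aromatic iodination with acid-activated NIS is directed para to the free hydroxyl group, so the iodine should enter at C4 between the bromine and the methyl group (any ortho isomer would be removed by chromatography).

**Step 2**
Reactants: 2 3-bromo-4-iodo-5-methylphenol
Product: 3 (3-bromo-4-iodo-5-methylphenoxy)tri(propan-2-yl)silane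
Conditions: TIPSCl (1.2 equiv), imidazole (2.5 equiv), DMF, rt
Reagents that add atoms: chlorotri(propan-2-yl)silane, CC(C)[Si](Cl)(C(C)C)C(C)C
Why: Silyl ether formation at the phenol installs a group that should withstand aqueous base, palladium catalysis, organozinc reagents and dilute acid, and that leaves with fluoride at the end.

**Step 3**
Reactants: 3 (3-bromo-4-iodo-5-methylphenoxy)tri(propan-2-yl)silane; 4 (R)-(−)-linalool
Product: 6 (3R)-1-[2-bromo-6-methyl-4-(triisopropylsilyloxy)phenyl]-3,7-dimethyloct-6-en-3-ol, via B-alkyl-9-BBN borane 5 (not isolated)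
Conditions: 4 (1.3 equiv), 9-BBN dimer (2.8 equiv B–H), THF, 0 °C to rt; then 3 (1.0 equiv), Pd(dppf)Cl2 (5 mol %), 3 M aq. K3PO4, DMF, 50 °C
Reagents that add atoms: none
Why: Anti-Markovnikov hydroboration of the monosubstituted vinyl group by 9-BBN (the trisubstituted olefin is left alone and the excess reagent accounts for the free hydroxyl) is followed by B-alkyl Suzuki–Miyaura coupling at the C–I bond, which undergoes oxidative addition far faster than the neighbouring C–Br bond; the carbinol stereocentre is not touched.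

**Step 4**
Reactants: 6 (3R)-1-[2-bromo-6-methyl-4-(triisopropylsilyloxy)phenyl]-3,7-dimethyloct-6-en-3-ol
Product: 7 (2R)-2,5-dimethyl-2-(4-methylpent-3-en-1-yl)-7-(triisopropylsilyloxy)chromane
Conditions: Pd(OAc)2 (5 mol %), 2-(di-tert-butylphosphino)-1,1'-binaphthyl (6 mol %), Cs2CO3 (1.5 equiv), toluene, 80 °C
Reagents that add atoms: none
Why: Intramolecular palladium-catalysed C–O coupling (Buchwald-type etherification) of the tertiary alkoxide, which has no hydrogen on its carbinol carbon for β-hydride elimination, closes the six-membered dihydropyran ring by O1–C8a bond formation; the stereocentre keeps its configuration because only its O–H bond changes.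

**Step 5**
Reactants: 7 (2R)-2,5-dimethyl-2-(4-methylpent-3-en-1-yl)-7-(triisopropylsilyloxy)chromane
Product: 9 3-[(2S)-2,5-dimethyl-7-(triisopropylsilyloxy)chroman-2-yl]propanal, via vicinal diol 8 (not isolated)
Conditions: OsO4 (2 mol %), NaIO4 (4 equiv), 2,6-lutidine (2 equiv), 1,4-dioxane/H2O 3:1, rt
Reagents that add atoms: osmium tetroxide, O=[Os](=O)(=O)=O (delivers the aldehyde oxygen and is restored by sodium periodate, [Na+].[O-]I(=O)(=O)=O)
Why: Lemieux–Johnson oxidative cleavage: the electron-rich trisubstituted olefin is dihydroxylated by catalytic OsO4 and the diol is cleaved by periodate, with 2,6-lutidine suppressing over-oxidation, while the arene and the silyl ether should be inert.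

**Step 6**
Reactants: 9 3-[(2S)-2,5-dimethyl-7-(triisopropylsilyloxy)chroman-2-yl]propanal
Product: 10 (2R)-2-(4,4-dichlorobut-3-en-1-yl)-2,5-dimethyl-7-(triisopropylsilyloxy)chromane
Conditions: PPh3 (3 equiv), BrCCl3 (1.5 equiv), MeCN, 0 °C to rt
Reagents that add atoms: bromotrichloromethane, ClC(Cl)(Cl)Br
Why: Wittig-type dichloromethylenation (Ramirez-type olefination) by the ylide Ph3P=CCl2 formed in the flask converts the aldehyde under neutral conditions; the new olefin terminus bears two identical chlorines, so no geometry issue arises.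

**Step 7**
Reactants: 10 (2R)-2-(4,4-dichlorobut-3-en-1-yl)-2,5-dimethyl-7-(triisopropylsilyloxy)chromane; 11 [2-(1,3-dioxolan-2-yl)ethyl]zinc bromide
Product: 13 2-{(3E)-6-[(2R)-2,5-dimethyl-7-(triisopropylsilyloxy)chroman-2-yl]-3-methylhex-3-en-1-yl}-1,3-dioxolane, via (Z)-chloroalkene acetal 12 (not isolated)
Conditions: 11 (1.3 equiv, 0.5 M in THF), PdCl2(DPEphos) (5 mol %), THF/DMF 1:1, rt; then, same flask, Me2Zn (3 equiv), Pd(P(t-Bu)3)2 (5 mol %), 50 °C
Reagents that add atoms: dimethylzinc, C[Zn]C
Why: Zerovalent palladium bearing the wide-bite-angle DPEphos should insert selectively into the C–Cl bond of 10 that is trans to the C8 chain (the cis C–Cl bond is shielded by that chain); transmetalation with the primary alkylzinc 11 and fast reductive elimination, which the large bite angle favours over β-hydride elimination, then form the C5–C6 bond and leave the (Z)-chloroalkene 12. The remaining, hindered C–Cl bond should be activated only once the electron-rich Pd(P(t-Bu)3)2 is added, and its coupling with Me2Zn proceeds with retention, so the order of addition alone fixes the (E) geometry of the trisubstituted olefin. The closest known reaction type is the palladium-catalysed trans-selective monoalkylation of 2-alkyl-1,1-dichloro-1-alkenes with alkylzinc halides, followed by stereoretentive methylation of the resulting (Z)-2-chloroalkene (Negishi coupling). No ring is closed and no stereocentre is created; C2 of the chromane is remote and untouched. The selectivities needed are mono- over dialkylation and trans over cis substitution in the first stage, secured by the steric difference between the two chlorines and the low reactivity of the monochloride towards the DPEphos catalyst, and retention in the second stage, secured by the purely alkyl-substituted chloroalkene, which offers no easy path for isomerisation. The acetal, the aryl silyl ether and the chromane ether are inert to organozinc reagents.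

**Step 8**
Reactants: 13 2-{(3E)-6-[(2R)-2,5-dimethyl-7-(triisopropylsilyloxy)chroman-2-yl]-3-methylhex-3-en-1-yl}-1,3-dioxolane
Product: 14 (4E)-7-[(2R)-2,5-dimethyl-7-(triisopropylsilyloxy)chroman-2-yl]-4-methylhept-4-enal
Conditions: 1 M aq. HCl/THF 1:3, rt
Reagents that add atoms: water, O
Why: Acid-catalysed acetal hydrolysis in dilute aqueous acid at room temperature, conditions under which the aryl silyl ether, the chromane and the trisubstituted olefin should be stable.

**Step 9**
Reactants: 14 (4E)-7-[(2R)-2,5-dimethyl-7-(triisopropylsilyloxy)chroman-2-yl]-4-methylhept-4-enal; 15 ethyl 2-[bis(2,2,2-trifluoroethoxy)phosphoryl]propanoate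
Product: 16 ethyl (2Z,6E)-9-[(2R)-2,5-dimethyl-7-(triisopropylsilyloxy)chroman-2-yl]-2,6-dimethylnona-2,6-dienoate
Conditions: 15 (1.3 equiv), KN(SiMe3)2 (1.25 equiv), 18-crown-6 (3 equiv), THF, −78 °C; then 14, −78 °C
Reagents that add atoms: none
Why: Still–Gennari modification of the Horner–Wadsworth–Emmons reaction: with the bis(trifluoroethyl) phosphonate and a crown-ether-separated potassium counter-ion, elimination from the first-formed adduct outruns equilibration, which should give the (Z)-trisubstituted enoate under kinetic control.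

**Step 10**
Reactants: 16 ethyl (2Z,6E)-9-[(2R)-2,5-dimethyl-7-(triisopropylsilyloxy)chroman-2-yl]-2,6-dimethylnona-2,6-dienoate
Product: 18 (2Z,6E)-9-[(2R)-7-hydroxy-2,5-dimethylchroman-2-yl]-2,6-dimethylnona-2,6-dienoic acid, via phenol ethyl ester 17 (not isolated)
Conditions: Bu4NF (1.2 equiv), THF, 0 °C; then LiOH·H2O (10 equiv), MeOH/H2O, 40 °C; then 1 M aq. HCl to pH 3
Reagents that add atoms: lithium hydroxide, [Li+].[OH-]
Why: Fluoride cleaves the Si–O bond of the aryl silyl ether and hydroxide then saponifies the ethyl ester (ester hydrolysis); the (Z)-olefin should survive because the carboxylate formed is no Michael acceptor and the acidification is mild.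

**Compound list**

1 | 3-bromo-5-methylphenol | Cc1cc(O)cc(Br)c1 | starting material
2 | 3-bromo-4-iodo-5-methylphenol | Cc1cc(O)cc(Br)c1I | intermediate
3 | (3-bromo-4-iodo-5-methylphenoxy)tri(propan-2-yl)silane | Cc1cc(O[Si](C(C)C)(C(C)C)C(C)C)cc(Br)c1I | intermediate
4 | (R)-(−)-linalool, (3R)-3,7-dimethylocta-1,6-dien-3-ol | C=C[C@](C)(O)CCC=C(C)C | starting material
5 | (3S)-1-(9-borabicyclo[3.3.1]nonan-9-yl)-3,7-dimethyloct-6-en-3-ol (B-alkyl-9-BBN borane, drawn with free hydroxyl; same spatial arrangement as 4) | CC(C)=CCC[C@@](C)(O)CCB1C2CCCC1CCC2 | intermediate (not isolated)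
6 | (3R)-1-[2-bromo-6-methyl-4-(triisopropylsilyloxy)phenyl]-3,7-dimethyloct-6-en-3-ol | CC(C)=CCC[C@@](C)(O)CCc1c(C)cc(O[Si](C(C)C)(C(C)C)C(C)C)cc1Br | intermediate
7 | (2R)-2,5-dimethyl-2-(4-methylpent-3-en-1-yl)-7-(triisopropylsilyloxy)chromane | CC(C)=CCC[C@]1(C)CCc2c(C)cc(O[Si](C(C)C)(C(C)C)C(C)C)cc2O1 | intermediate
8 | 5-[(2S)-2,5-dimethyl-7-(triisopropylsilyloxy)chroman-2-yl]-2-methylpentane-2,3-diol (both C3 epimers) | CC(C)(O)C(O)CC[C@]1(C)CCc2c(C)cc(O[Si](C(C)C)(C(C)C)C(C)C)cc2O1 | intermediate (not isolated)
9 | 3-[(2S)-2,5-dimethyl-7-(triisopropylsilyloxy)chroman-2-yl]propanal | O=CCC[C@]1(C)CCc2c(C)cc(O[Si](C(C)C)(C(C)C)C(C)C)cc2O1 | intermediate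
10 | (2R)-2-(4,4-dichlorobut-3-en-1-yl)-2,5-dimethyl-7-(triisopropylsilyloxy)chromane | ClC(Cl)=CCC[C@]1(C)CCc2c(C)cc(O[Si](C(C)C)(C(C)C)C(C)C)cc2O1 | intermediate
11 | [2-(1,3-dioxolan-2-yl)ethyl]zinc bromide | Br[Zn]CCC1OCCO1 | starting material
12 | 2-{(3Z)-3-chloro-6-[(2R)-2,5-dimethyl-7-(triisopropylsilyloxy)chroman-2-yl]hex-3-en-1-yl}-1,3-dioxolane | Cl/C(CCC3OCCO3)=C\CC[C@]1(C)CCc2c(C)cc(O[Si](C(C)C)(C(C)C)C(C)C)cc2O1 | intermediate (not isolated)
13 | 2-{(3E)-6-[(2R)-2,5-dimethyl-7-(triisopropylsilyloxy)chroman-2-yl]-3-methylhex-3-en-1-yl}-1,3-dioxolane | C/C(CCC3OCCO3)=C\CC[C@]1(C)CCc2c(C)cc(O[Si](C(C)C)(C(C)C)C(C)C)cc2O1 | intermediate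
14 | (4E)-7-[(2R)-2,5-dimethyl-7-(triisopropylsilyloxy)chroman-2-yl]-4-methylhept-4-enal | C/C(CCC=O)=C\CC[C@]1(C)CCc2c(C)cc(O[Si](C(C)C)(C(C)C)C(C)C)cc2O1 | intermediate
15 | ethyl 2-[bis(2,2,2-trifluoroethoxy)phosphoryl]propanoate | CCOC(=O)C(C)P(=O)(OCC(F)(F)F)OCC(F)(F)F | starting material
16 | ethyl (2Z,6E)-9-[(2R)-2,5-dimethyl-7-(triisopropylsilyloxy)chroman-2-yl]-2,6-dimethylnona-2,6-dienoate | C/C(=C/CC/C(C)=C/CC[C@]1(C)CCc2c(C)cc(O[Si](C(C)C)(C(C)C)C(C)C)cc2O1)C(=O)OCC | intermediate
17 | ethyl (2Z,6E)-9-[(2R)-7-hydroxy-2,5-dimethylchroman-2-yl]-2,6-dimethylnona-2,6-dienoate | C/C(=C/CC/C(C)=C/CC[C@]1(C)CCc2c(C)cc(O)cc2O1)C(=O)OCC | intermediate (not isolated)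
18 | (2Z,6E)-9-[(2R)-7-hydroxy-2,5-dimethylchroman-2-yl]-2,6-dimethylnona-2,6-dienoic acid | C/C(=C/CC/C(C)=C/CC[C@]1(C)CCc2c(C)cc(O)cc2O1)C(=O)O | target

**Summary**

Total step count: 10. Longest linear sequence: 10 steps (1 to 18); linalool 4 enters at step 3, zinc reagent 11 at step 7 and phosphonate 15 at step 9.

Steps most likely to fail:

Step 7. The one-flask double coupling may lose site and stereocontrol: alkylzinc left over from the first stage may enter a second time, or the order of the two substitutions may blur. Fallback: from dichloroalkene 10, n-BuLi (2.2 equiv, THF, −78 to 0 °C) followed by MeI would give the 2-alkyne (2R)-2,5-dimethyl-2-(pent-3-yn-1-yl)-7-(triisopropylsilyloxy)chromane F1. Hydrozirconation with excess Cp2Zr(H)Cl (THF, 50 °C, thermodynamic regiocontrol placing zirconium on the methyl-bearing carbon) and iodinolysis (I2, 0 °C) would give the iodoalkene (2R)-2-[(3E)-4-iodopent-3-en-1-yl]-2,5-dimethyl-7-(triisopropylsilyloxy)chromane F2. A separate Negishi coupling of F2 with zinc reagent 11 (Pd(dppf)Cl2, THF, 50 °C) forms the same C5–C6 bond with retention and rejoins the route at acetal 13.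

Step 3. Transmetalation at the di-ortho-substituted arylpalladium iodide may be slow, allowing protodehalogenation or competing oxidative addition at the C–Br bond. Fallback: from aryl iodide 3 and linalool 4, a Heck arylation of the vinyl group (Pd(OAc)2, Bu4NCl, NaHCO3, DMF, 60 °C) would give the styrenyl alcohol (1E,3R)-1-[2-bromo-6-methyl-4-(triisopropylsilyloxy)phenyl]-3,7-dimethylocta-1,6-dien-3-ol F3. Diimide reduction (2-nitrobenzenesulfonyl hydrazide, Et3N, CH2Cl2, rt) should saturate the disubstituted styrene double bond much faster than the trisubstituted olefin and rejoin the route at alcohol 6.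

Step 9. Z-selectivity may erode in the olefination of the unhindered aldehyde with the α-methyl phosphonate. Fallback: from aldehyde 14, a Wittig reaction with Ph3P=C(I)CH3 (from ethyltriphenylphosphonium iodide, n-BuLi, I2, then NaN(SiMe3)2, THF, −78 °C) would give the iodoalkene (2R)-2-[(3E,7Z)-8-iodo-4-methylnona-3,7-dien-1-yl]-2,5-dimethyl-7-(triisopropylsilyloxy)chromane F4, with iodine cis to the chain. Palladium-catalysed ethoxycarbonylation (Pd(PPh3)2Cl2, CO 1 atm, EtOH, Et3N, DMF, 60 °C) proceeds with retention and rejoins the route at ester 16.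

**Further compounds**

F1 | step 7 | (2R)-2,5-dimethyl-2-(pent-3-yn-1-yl)-7-(triisopropylsilyloxy)chromane | CC#CCC[C@]1(C)CCc2c(C)cc(O[Si](C(C)C)(C(C)C)C(C)C)cc2O1
F2 | step 7 | (2R)-2-[(3E)-4-iodopent-3-en-1-yl]-2,5-dimethyl-7-(triisopropylsilyloxy)chromane | C/C(I)=C\CC[C@]1(C)CCc2c(C)cc(O[Si](C(C)C)(C(C)C)C(C)C)cc2O1
F3 | step 3 | (1E,3R)-1-[2-bromo-6-methyl-4-(triisopropylsilyloxy)phenyl]-3,7-dimethylocta-1,6-dien-3-ol | CC(C)=CCC[C@@](C)(O)/C=C/c1c(C)cc(O[Si](C(C)C)(C(C)C)C(C)C)cc1Br
F4 | step 9 | (2R)-2-[(3E,7Z)-8-iodo-4-methylnona-3,7-dien-1-yl]-2,5-dimethyl-7-(triisopropylsilyloxy)chromane | I/C(C)=C\CC/C(C)=C/CC[C@]1(C)CCc2c(C)cc(O[Si](C(C)C)(C(C)C)C(C)C)cc2O1
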